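Numbering ring A as C1 (sulfated chain), C2 (bridging carbon to ring B), C3 (Br), C4 and C5 (O), C6 (H), the route disconnects C2–C3 and C1–C6: C3–C6 map onto 3,4-dimethoxythiophene, and because C3 lies beside C2, a silicon on C3 can be tied to a carbinol oxygen on the bridging carbon. Heating precursor 14, a 2-silylated 3,4-dimethoxythiophene 1,1-dioxide whose diethylsilyl group is bound through oxygen to the ring B propargylic carbinol, should in one operation form both bonds of ring A, close a five-membered oxasilole, expel SO2 and leave silicon at C3 as the placeholder for bromine.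

Key step: step 7

Assumption: the target is made in the acid form that is drawn and is achiral; compounds 7 and 12 to 18 carry one stereocentre, are racemic, and lose it in step 9.

Design remark: silicon carries two ethyl groups, bulkier than methyl so that the silyl ether and the C–Si bond next to the sulfone survive handling and dimerisation of the dioxide is disfavoured, yet small enough not to block ipso attack in step 8. The chain oxygen is a benzyl ether so that one BBr3 treatment unveils all five hydroxyls.

Step 1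
Reactants: 1 vanillin
Product: 3 2,3-dibromo-4-hydroxy-5-methoxybenzaldehyde (5,6-dibromovanillin), via 5-bromovanillin 2 (not isolated)
Conditions: Br2 (1.05 equiv), AcOH, rt; then Fe powder (0.1 equiv), Br2 (1.2 equiv), rt → 50 °C
Reagents that add atoms: bromine, BrBr
Why: Electrophilic aromatic bromination, in which the first bromine should enter ortho to the free phenol and the second, assisted by FeBr3 formed from the Fe powder, should enter the position para to the methoxy group, the established pattern for vanillin.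

Step 2
Reactants: 3 2,3-dibromo-4-hydroxy-5-methoxybenzaldehyde
Product: 4 2,3-dibromo-4,5-dimethoxybenzaldehyde
Conditions: MeI (1.5 equiv), K2CO3, DMF, rt
Reagents that add atoms: iodomethane, CI
Why: Williamson O-methylation (SN2 of the phenoxide on MeI) should proceed readily even for a phenol flanked by Br and OMe.

Step 3
Reactants: 5 benzyl but-3-yn-1-yl ether; 4 2,3-dibromo-4,5-dimethoxybenzaldehyde
Product: 7 rac-5-(benzyloxy)-1-(2,3-dibromo-4,5-dimethoxyphenyl)pent-2-yn-1-ol, via lithium acetylide of 5 6 (not isolated)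
Conditions: 5 (1.2 equiv), n-BuLi (1.1 equiv), THF, −78 °C; then 4, −78 → −20 °C; aq. NH4Cl
Reagents that add atoms: none
Why: Acetylide 1,2-addition to an aldehyde, in which no alkyllithium remains to exchange with the aryl bromides, and the new carbinol centre forms without control (racemic), which is immaterial because it is reduced to CH2 in step 9.

Step 4
Reactants: 8 3,4-dimethoxythiophene; 9 dichlorodiethylsilane
Product: 11 chloro(diethyl)(3,4-dimethoxythiophen-2-yl)silane, via 2-lithio-3,4-dimethoxythiophene 10 (not isolated)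
Conditions: n-BuLi (1.05 equiv), THF, −78 → 0 °C; cannulated into 9 (3 equiv), THF, −78 °C → rt; Kugelrohr distillation
Reagents that add atoms: none
Why: α-Lithiation of the thiophene next to sulfur and the methoxy group followed by nucleophilic substitution at silicon, with inverse addition to excess dichlorosilane favouring monosubstitution.

Step 5
Reactants: 7 rac-5-(benzyloxy)-1-(2,3-dibromo-4,5-dimethoxyphenyl)pent-2-yn-1-ol; 11 chloro(diethyl)(3,4-dimethoxythiophen-2-yl)silane
Product: 12 rac-{[5-(benzyloxy)-1-(2,3-dibromo-4,5-dimethoxyphenyl)pent-2-yn-1-yl]oxy}(diethyl)(3,4-dimethoxythiophen-2-yl)silane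
Conditions: 11 (1.3 equiv), imidazole (2.5 equiv), DMAP (0.1 equiv), CH2Cl2, 0 °C → rt; Et3N-deactivated silica
Reagents that add atoms: none
Why: Imidazole/DMAP-promoted O-silylation of a secondary alcohol by a chlorosilane (silyl ether formation) is routine for a silane of triethylsilyl-like size.

Step 6
Reactants: 12 rac-{[5-(benzyloxy)-1-(2,3-dibromo-4,5-dimethoxyphenyl)pent-2-yn-1-yl]oxy}(diethyl)(3,4-dimethoxythiophen-2-yl)silane
Product: 14 rac-2-[{[5-(benzyloxy)-1-(2,3-dibromo-4,5-dimethoxyphenyl)pent-2-yn-1-yl]oxy}(diethyl)silyl]-3,4-dimethoxythiophene 1,1-dioxide, via thiophene S-oxide 13 (not isolated)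
Conditions: DMDO (2.5 equiv, ca. 0.07 M in acetone), CH2Cl2, −40 → 0 °C; evaporation at ≤0 °C, used at once
Reagents that add atoms: dimethyldioxirane, CC1(C)OO1
Why: Electrophilic oxygen transfer from the dioxirane to sulfur (thiophene to thiophene 1,1-dioxide via the S-oxide) is a neutral oxidation known for thiophenes, 2-silyl ones included, leaves only acetone, so the labile Si–O and C–Si bonds should survive, and should outpace oxidation of the alkyne and the benzyl ether.

Step 7
Reactants: 14 rac-2-[{[5-(benzyloxy)-1-(2,3-dibromo-4,5-dimethoxyphenyl)pent-2-yn-1-yl]oxy}(diethyl)silyl]-3,4-dimethoxythiophene 1,1-dioxide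
Product: 16 rac-4-[2-(benzyloxy)ethyl]-3-(2,3-dibromo-4,5-dimethoxyphenyl)-1,1-diethyl-6,7-dimethoxy-1,3-dihydro-2,1-benzoxasilole, via bridged sulfone cycloadduct 15 (not isolated)
Conditions: PhMe (0.005 M), BHT (cat.), Ar sparge, 80 → 110 °C
Reagents that add atoms: none
Why: Proposed new method: the thiophene 1,1-dioxide is a non-aromatic cyclic diene, and on heating its C2 and C5 termini should add suprafacially across the tethered alkyne in an intramolecular [4+2] cycloaddition to give bridged sulfone 15, which loses SO2 by cheletropic extrusion so that ring A emerges aromatic without an oxidant. The closest known reactions are intermolecular Diels–Alder reactions of thiophene 1,1-dioxides with alkynes followed by SO2 loss and silicon-tethered intramolecular Diels–Alder reactions of silyl ethers. Ring A is closed by the two new sigma bonds (thiophene C2 to the carbinol-bearing alkyne carbon, thiophene C5 to the chain-bearing alkyne carbon), and the five-membered oxasilole is closed in fused, 5-exo-dig fashion by the first of these bonds, the long Si–C and Si–O bonds easing strain in the three-atom tether. No stereocentre is created in 16, since the bridgeheads of 15 become arene carbons and the racemic carbinol centre is carried through unchanged. The selectivity needed is regiochemical (silicon-bearing carbon to the carbinol-bearing alkyne carbon) and is enforced by the short Si–O–CH tether, which cannot reach the opposite orientation, while the two methoxy groups raise the diene HOMO towards the unactivated alkyne and the diethylsilyl group, the 3,4-substituents and high dilution hold back bimolecular dimerisation of the dioxide.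

Step 8
Reactants: 16 rac-4-[2-(benzyloxy)ethyl]-3-(2,3-dibromo-4,5-dimethoxyphenyl)-1,1-diethyl-6,7-dimethoxy-1,3-dihydro-2,1-benzoxasilole
Product: 18 rac-{6-[2-(benzyloxy)ethyl]-2-bromo-3,4-dimethoxyphenyl}(2,3-dibromo-4,5-dimethoxyphenyl)methanol, via bromosilyl ether 17 (not isolated)
Conditions: Br2 (1.05 equiv), NaHCO3 (s), CH2Cl2, −78 → −20 °C, dark; then K2CO3, MeOH, rt
Reagents that add atoms: bromine, BrBr
Why: Electrophilic ipso-bromodesilylation, in which attack at C3 gives a Wheland cation stabilised by the C–Si bond and the ortho methoxy group, bromide then cleaves C–Si to bromosilyl ether 17, and methanolysis frees the carbinol, whereas C6–H lacks silicon assistance and ring B is deactivated by two bromines.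

Step 9
Reactants: 18 rac-{6-[2-(benzyloxy)ethyl]-2-bromo-3,4-dimethoxyphenyl}(2,3-dibromo-4,5-dimethoxyphenyl)methanol
Product: 19 1-[2-(benzyloxy)ethyl]-3-bromo-2-[(2,3-dibromo-4,5-dimethoxyphenyl)methyl]-4,5-dimethoxybenzene
Conditions: Et3SiH (3 equiv), TFA (10 equiv), CH2Cl2, 0 °C → rt
Reagents that add atoms: none
Why: Ionic hydrogenation, in which TFA ionises the diarylcarbinol to a cation stabilised by a para-methoxy group on each ring and the silane delivers hydride, removing the only stereocentre while the aryl bromides and the primary benzyl ether stay untouched.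

Step 10
Reactants: 19 1-[2-(benzyloxy)ethyl]-3-bromo-2-[(2,3-dibromo-4,5-dimethoxyphenyl)methyl]-4,5-dimethoxybenzene
Product: 20 3-bromo-4-[(2,3-dibromo-4,5-dihydroxyphenyl)methyl]-5-(2-hydroxyethyl)benzene-1,2-diol
Conditions: BBr3 (10 equiv), CH2Cl2, −78 → 0 °C; ice-water quench under Ar
Reagents that add atoms: none
Why: Lewis-acid ether cleavage, in which BBr3 coordinates each ether oxygen and bromide attacks the methyl or benzylic carbon (SN2), the low temperature keeping the primary alkyl borate from turning into an alkyl bromide.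

Step 11
Reactants: 20 3-bromo-4-[(2,3-dibromo-4,5-dihydroxyphenyl)methyl]-5-(2-hydroxyethyl)benzene-1,2-diol
Product: 21 2-{3-bromo-2-[(2,3-dibromo-4,5-dihydroxyphenyl)methyl]-4,5-dihydroxyphenyl}ethyl hydrogen sulfate (CNP0136879.0)
Conditions: H2SO4 (1.1 equiv), DCC (5 equiv), DMF, 0 °C; filtration; C18 chromatography (H2O/MeCN)
Reagents that add atoms: sulfuric acid, OS(=O)(=O)O
Why: Carbodiimide-mediated sulfation, in which the O-sulfonylisourea from DCC and H2SO4 should transfer the sulfo group to the primary alkanol much faster than to phenols, here also hindered and made less nucleophilic by ortho bromine, so a near-stoichiometric charge of acid should give the mono alkyl hydrogen sulfate.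

Compound list
1 | vanillin | COc1cc(C=O)ccc1O | starting material
2 | 5-bromovanillin (3-bromo-4-hydroxy-5-methoxybenzaldehyde) | COc1cc(C=O)cc(Br)c1O | intermediate
3 | 2,3-dibromo-4-hydroxy-5-methoxybenzaldehyde (5,6-dibromovanillin) | COc1cc(C=O)c(Br)c(Br)c1O | intermediate
4 | 2,3-dibromo-4,5-dimethoxybenzaldehyde | COc1cc(C=O)c(Br)c(Br)c1OC | intermediate
5 | benzyl but-3-yn-1-yl ether, [(but-3-yn-1-yloxy)methyl]benzene | C#CCCOCc1ccccc1 | starting material
6 | lithium acetylide of 5, [4-(benzyloxy)but-1-yn-1-yl]lithium | [Li]C#CCCOCc1ccccc1 | intermediate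
7 | rac-5-(benzyloxy)-1-(2,3-dibromo-4,5-dimethoxyphenyl)pent-2-yn-1-ol | OC(C#CCCOCc1ccccc1)c1cc(OC)c(OC)c(Br)c1Br | intermediate
8 | 3,4-dimethoxythiophene | COc1cscc1OC | starting material
9 | dichlorodiethylsilane | CC[Si](Cl)(Cl)CC | starting material
10 | 2-lithio-3,4-dimethoxythiophene | [Li]c1scc(OC)c1OC | intermediate
11 | chloro(diethyl)(3,4-dimethoxythiophen-2-yl)silane | CC[Si](Cl)(CC)c1scc(OC)c1OC | intermediate
12 | rac-{[5-(benzyloxy)-1-(2,3-dibromo-4,5-dimethoxyphenyl)pent-2-yn-1-yl]oxy}(diethyl)(3,4-dimethoxythiophen-2-yl)silane | CC[Si](CC)(OC(C#CCCOCc1ccccc1)c1cc(OC)c(OC)c(Br)c1Br)c1scc(OC)c1OC | intermediate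
13 | thiophene S-oxide of 12 (1-oxide, mixture of diastereomers) | CC[Si](CC)(OC(C#CCCOCc1ccccc1)c1cc(OC)c(OC)c(Br)c1Br)C1=C(OC)C(OC)=CS1=O | intermediate
14 | rac-2-[{[5-(benzyloxy)-1-(2,3-dibromo-4,5-dimethoxyphenyl)pent-2-yn-1-yl]oxy}(diethyl)silyl]-3,4-dimethoxythiophene 1,1-dioxide | CC[Si](CC)(OC(C#CCCOCc1ccccc1)c1cc(OC)c(OC)c(Br)c1Br)C1=C(OC)C(OC)=CS1(=O)=O | intermediate
15 | bridged sulfone cycloadduct (7-thiabicyclo[2.2.1]hepta-2,5-diene 7,7-dioxide fused to the oxasilole, mixture of diastereomers) | COC1=C(OC)C23[Si](CC)(CC)OC(c4cc(OC)c(OC)c(Br)c4Br)C2=C(CCOCc2ccccc2)C1S3(=O)=O | intermediate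
16 | rac-4-[2-(benzyloxy)ethyl]-3-(2,3-dibromo-4,5-dimethoxyphenyl)-1,1-diethyl-6,7-dimethoxy-1,3-dihydro-2,1-benzoxasilole | COc1cc(CCOCc4ccccc4)c2C(c3cc(OC)c(OC)c(Br)c3Br)O[Si](CC)(CC)c2c1OC | intermediate
17 | rac-bromo{[{6-[2-(benzyloxy)ethyl]-2-bromo-3,4-dimethoxyphenyl}(2,3-dibromo-4,5-dimethoxyphenyl)methyl]oxy}diethylsilane | CC[Si](Br)(CC)OC(c1c(CCOCc2ccccc2)cc(OC)c(OC)c1Br)c1cc(OC)c(OC)c(Br)c1Br | intermediate
18 | rac-{6-[2-(benzyloxy)ethyl]-2-bromo-3,4-dimethoxyphenyl}(2,3-dibromo-4,5-dimethoxyphenyl)methanol | OC(c1c(CCOCc2ccccc2)cc(OC)c(OC)c1Br)c1cc(OC)c(OC)c(Br)c1Br | intermediate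
19 | 1-[2-(benzyloxy)ethyl]-3-bromo-2-[(2,3-dibromo-4,5-dimethoxyphenyl)methyl]-4,5-dimethoxybenzene | COc1cc(CCOCc2ccccc2)c(Cc2cc(OC)c(OC)c(Br)c2Br)c(Br)c1OC | intermediate
20 | 3-bromo-4-[(2,3-dibromo-4,5-dihydroxyphenyl)methyl]-5-(2-hydroxyethyl)benzene-1,2-diol | OCCc1cc(O)c(O)c(Br)c1Cc1cc(O)c(O)c(Br)c1Br | intermediate
21 | 2-{3-bromo-2-[(2,3-dibromo-4,5-dihydroxyphenyl)methyl]-4,5-dihydroxyphenyl}ethyl hydrogen sulfate | O=S(=O)(O)OCCc1cc(O)c(O)c(Br)c1Cc1cc(O)c(O)c(Br)c1Br | target

Total steps: 11. Longest linear sequence: 10 (steps 1, 2, 3, 5, 6, 7, 8, 9, 10, 11 from vanillin).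

Steps most likely to fail

1. Step 7 (Proposed new method). The cycloaddition may be too slow to compete with bimolecular dimerisation of the dioxide or with cleavage of the C–Si bond next to the sulfone. The same weakness would show if the dioxide decomposes during step 6. The fallback uses only known reactions, sets out from 2 (obtained by stopping step 1 after the first equivalent of Br2) and from 4, and comes back at 18. Compound 2 is O-methylated (MeI, K2CO3, DMF) to 3-bromo-4,5-dimethoxybenzaldehyde F1. Wittig methylenation (Ph3PCH3Br, KOtBu, THF) gives 1-bromo-5-ethenyl-2,3-dimethoxybenzene F2. Hydroboration and oxidation (9-BBN, THF; NaOH, H2O2) give 2-(3-bromo-4,5-dimethoxyphenyl)ethan-1-ol F3. Benzylation (NaH, BnBr, DMF) gives 1-[2-(benzyloxy)ethyl]-3-bromo-4,5-dimethoxybenzene F4. Iodination (NIS, TFA cat., MeCN) should occur para to the C5 methoxy group, the same orientation as the second bromination of step 1, giving 1-[2-(benzyloxy)ethyl]-3-bromo-2-iodo-4,5-dimethoxybenzene F5. Selective iodine–magnesium exchange (iPrMgCl·LiCl, THF, −40 °C) gives {6-[2-(benzyloxy)ethyl]-2-bromo-3,4-dimethoxyphenyl}magnesium chloride F6, which is added to aldehyde 4 (−40 → 0 °C) to give carbinol 18, from which steps 9 to 11 follow unchanged.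

2. Step 8. Bromine may attack C6–H of ring A in competition with the ipso position, because an alkoxy-substituted, ring-bound silicon directs less strongly than a trialkylsilyl group, and any HBr so formed would cause protodesilylation. The fallback sets out from 16 and comes back at 18. The oxasilole is opened at silicon with MeMgBr (THF, 0 °C → rt), as is known for cyclic benzylic silyl ethers, giving rac-{6-[2-(benzyloxy)ethyl]-2-[diethyl(methyl)silyl]-3,4-dimethoxyphenyl}(2,3-dibromo-4,5-dimethoxyphenyl)methanol F7. Its trialkylsilyl group then undergoes classical ipso-bromodesilylation (Br2 or NBS, CH2Cl2, −78 °C) to give 18 directly.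

3. Step 11. Phenolic hydroxyls may be sulfated alongside the primary alcohol, and the free catechols may oxidise during handling. The fallback sets out from 20 and comes back at 21. Persilylation (TBSCl, imidazole, DMF) gives the pentakis(tert-butyldimethylsilyl) ether F8. Mild acid methanolysis (CSA, MeOH, 0 °C) removes only the primary alkyl silyl ether, aryl silyl ethers being far more acid-stable, to give the tetrakis(silyl) alcohol F9. Sulfation with SO3·pyridine (pyridine, rt) gives the tetrakis(silyl) alkyl hydrogen sulfate F10. KHF2 in MeOH then cleaves the four aryl silyl ethers without touching the sulfate ester, and acidic ion exchange returns 21.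

Further compounds
F1 | step 7 | 3-bromo-4,5-dimethoxybenzaldehyde | COc1cc(C=O)cc(Br)c1OC
F2 | step 7 | 1-bromo-5-ethenyl-2,3-dimethoxybenzene | COc1cc(C=C)cc(Br)c1OC
F3 | step 7 | 2-(3-bromo-4,5-dimethoxyphenyl)ethan-1-ol | COc1cc(CCO)cc(Br)c1OC
F4 | step 7 | 1-[2-(benzyloxy)ethyl]-3-bromo-4,5-dimethoxybenzene | COc1cc(CCOCc2ccccc2)cc(Br)c1OC
F5 | step 7 | 1-[2-(benzyloxy)ethyl]-3-bromo-2-iodo-4,5-dimethoxybenzene | COc1cc(CCOCc2ccccc2)c(I)c(Br)c1OC
F6 | step 7 | {6-[2-(benzyloxy)ethyl]-2-bromo-3,4-dimethoxyphenyl}magnesium chloride | COc1cc(CCOCc2ccccc2)c([Mg]Cl)c(Br)c1OC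
F7 | step 8 | rac-{6-[2-(benzyloxy)ethyl]-2-[diethyl(methyl)silyl]-3,4-dimethoxyphenyl}(2,3-dibromo-4,5-dimethoxyphenyl)methanol | OC(c1c(CCOCc2ccccc2)cc(OC)c(OC)c1[Si](C)(CC)CC)c1cc(OC)c(OC)c(Br)c1Br
F8 | step 11 | pentakis(tert-butyldimethylsilyl) ether of 20 | CC(C)(C)[Si](C)(C)OCCc1cc(O[Si](C)(C)C(C)(C)C)c(O[Si](C)(C)C(C)(C)C)c(Br)c1Cc1cc(O[Si](C)(C)C(C)(C)C)c(O[Si](C)(C)C(C)(C)C)c(Br)c1Br
F9 | step 11 | tetrakis(aryl tert-butyldimethylsilyl) ether of 20 with free primary alcohol | OCCc1cc(O[Si](C)(C)C(C)(C)C)c(O[Si](C)(C)C(C)(C)C)c(Br)c1Cc1cc(O[Si](C)(C)C(C)(C)C)c(O[Si](C)(C)C(C)(C)C)c(Br)c1Br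
F10 | step 11 | tetrakis(aryl tert-butyldimethylsilyl) ether of 21 | O=S(=O)(O)OCCc1cc(O[Si](C)(C)C(C)(C)C)c(O[Si](C)(C)C(C)(C)C)c(Br)c1Cc1cc(O[Si](C)(C)C(C)(C)C)c(O[Si](C)(C)C(C)(C)C)c(Br)c1Br
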